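**Retrosynthetic overview**
1. C2–Br ⇒ C2=O. The 2-bromoindole is the deoxybrominated, aromatised form of 4,5,6-tribromo-3-(methylsulfanyl)oxindole, so no indole is ever brominated or sulfenylated with an electrophile.
2. N1–C2 ⇒ lactamisation of an ortho-amino aryl(methylsulfanyl)acetate. The five-membered ring is the only ring formed; the benzene ring is bought with its three bromines.
3. C3–C3a (key bond) ⇒ [2,3]-sigmatropic shift of an N-aryl azasulfonium ylide. The ester α-carbon and the aniline ortho-carbon are both innate nucleophiles. They can be joined because oxidation at nitrogen turns the ring into the acceptor. The sulfur tether is kept as the SMe group of the target.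
4. Starting materials: 3,4,5-tribromoaniline (mirror-symmetric, both ortho carbons equivalent, so only the 4,5,6-tribromo pattern can arise) and ethyl (methylsulfanyl)acetate.

Assumption: the target is a planar, achiral indole with no stereocentre, so there is no enantiomer to select; transient stereocentres in the intermediates are racemic and are erased in the last step; both starting materials, t-BuOCl and POBr3 are taken as catalogue chemicals.

**Step 1**
Reactants: 1 3,4,5-tribromoaniline; 2 ethyl (methylsulfanyl)acetate
Product: 7 rac-4,5,6-tribromo-3-(methylsulfanyl)-1,3-dihydro-2H-indol-2-one, via N-chloro-3,4,5-tribromoaniline 3 (not isolated), via azasulfonium chloride 4 (not isolated), via azasulfonium ylide 5 (not isolated), via amino ester 6 (not isolated)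
Conditions: t-BuOCl (1.05 equiv), CH2Cl2, −70 °C; 2 (1.2 equiv), −70 °C, 2 h; Et3N (1.5 equiv), −70 °C to 40 °C; then 2 M aq HCl, Et2O–THF, rt, 16 h
Reagents that add atoms: none
Why: This is a Gassman oxindole synthesis, in which N-chlorination lets sulfide 2 bind to nitrogen, Et3N removes the more acidic ester-flanked S–CH2 proton, and ylide 5 undergoes a Sommelet–Hauser-type [2,3]-sigmatropic shift that bonds the ester α-carbon to the aniline ortho-carbon (two innately nucleophilic carbons, coupled because the N–S+ unit makes the ring the acceptor); the reaction type works best with electron-poor anilines, tolerates a flanking meta substituent, can give only one regioisomer here, and is finished by acid-catalysed 5-exo lactamisation of 6, with the C3 stereocentre formed racemic and erased in step 2.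

**Step 2**
Reactants: 7 rac-4,5,6-tribromo-3-(methylsulfanyl)-1,3-dihydro-2H-indol-2-one
Product: 9 2,4,5,6-tetrabromo-3-(methylsulfanyl)-1H-indole, via indol-2-yl phosphorodibromidate 8 (not isolated)
Conditions: POBr3 (2.5 equiv), ClCH2CH2Cl, 80 °C, 1 h; then imidazole (1.2 equiv), 80 °C; cold aq NaHCO3 quench
Reagents that add atoms: phosphorus oxybromide (POBr3), O=P(Br)(Br)Br
Why: This is a lactam deoxybromination of the Vilsmeier type (the standard oxindole to 2-bromoindole conversion), in which the lactam oxygen is phosphorylated to 8 and bromide displaces the phosphate at C2 by addition–elimination, driven by aromatisation, so bromine enters only where oxygen was, no electrophilic bromine meets the sulfide or C7–H, and the racemic C3 centre becomes planar.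

**Compound list**
1 | 3,4,5-tribromoaniline | Nc1cc(Br)c(Br)c(Br)c1 | starting material
2 | ethyl (methylsulfanyl)acetate | CCOC(=O)CSC | starting material
3 | N-chloro-3,4,5-tribromoaniline | ClNc1cc(Br)c(Br)c(Br)c1 | intermediate
4 | (2-ethoxy-2-oxoethyl)(methyl)[(3,4,5-tribromophenyl)amino]sulfonium chloride, racemic at sulfur | CCOC(=O)C[S+](C)Nc1cc(Br)c(Br)c(Br)c1.[Cl-] | intermediate
5 | 2-ethoxy-1-{methyl[(3,4,5-tribromophenyl)amino]sulfonio}-2-oxoethan-1-ide (azasulfonium ylide), racemic | CCOC(=O)[CH-][S+](C)Nc1cc(Br)c(Br)c(Br)c1 | intermediate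
6 | rac-ethyl 2-(2-amino-4,5,6-tribromophenyl)-2-(methylsulfanyl)acetate | CCOC(=O)C(SC)c1c(N)cc(Br)c(Br)c1Br | intermediate
7 | rac-4,5,6-tribromo-3-(methylsulfanyl)-1,3-dihydro-2H-indol-2-one | CSC1C(=O)Nc2cc(Br)c(Br)c(Br)c12 | intermediate
8 | 4,5,6-tribromo-3-(methylsulfanyl)-1H-indol-2-yl phosphorodibromidate | CSc1c(OP(=O)(Br)Br)[nH]c2cc(Br)c(Br)c(Br)c12 | intermediate
9 | 2,4,5,6-tetrabromo-3-(methylsulfanyl)-1H-indole (achiral) | CSc1c(Br)[nH]c2cc(Br)c(Br)c(Br)c12 | target

**Total step count:** 2. **Longest linear sequence:** 2.

**Steps most likely to fail** (the route has only two steps, so both are ranked)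

1. Step 1 carries the highest risk.
   - Risk: Compound 1 is a very weak base, and the new bond must form at a ring carbon flanked by bromine. Salt 4 may form slowly. The base may also take the N–H proton instead of the C–H proton and stall the shift. Warming with Et3N is already built into the conditions for this reason.
   - Fallback, from 1 back to 7: the same C3–C3a bond is made by a cationic route instead of a pericyclic one. Compound 1 is acylated with (methylsulfanyl)acetyl chloride and pyridine in CH2Cl2 to give 2-(methylsulfanyl)-N-(3,4,5-tribromophenyl)acetamide F1. N-Chlorosuccinimide in CH2Cl2 at 0 °C then gives rac-2-chloro-2-(methylsulfanyl)-N-(3,4,5-tribromophenyl)acetamide F2. SnCl4 in ClCH2CH2Cl (rt to 60 °C) ionises the C–Cl bond to the acyl thionium pentachlorostannate F3, an α-carbonyl cation equivalent. This ion closes on the ortho carbon in a Pummerer-type Friedel–Crafts cyclisation and delivers 7.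

2. Step 2.
   - Risk: The lactam of 7 is electron-poor and crowded by the peri bromine, so O-phosphorylation may be slow. Hot acid could also erode the C–S bond.
   - Fallback, from 1 back to 9: C2 is carried at the aldehyde level and its bromine is added last as an electrophile. Compound 1 is N-chlorinated to 3 as in step 1 and treated at −70 °C with (methylsulfanyl)acetaldehyde dimethyl acetal. This gives (2,2-dimethoxyethyl)(methyl)[(3,4,5-tribromophenyl)amino]sulfonium chloride F4. Et3N converts it into the acetal azasulfonium ylide F5, which rearranges to rac-3,4,5-tribromo-2-[2,2-dimethoxy-1-(methylsulfanyl)ethyl]aniline F6. Treatment with 1 M HCl in Et2O–THF closes and aromatises F6 to 4,5,6-tribromo-3-(methylsulfanyl)-1H-indole F7 (Gassman indole synthesis). N-Bromosuccinimide (1.0 equiv, CH2Cl2, −20 to 0 °C) then brominates C2, the only open pyrrole position, to give 9. The benzo ring is too deactivated to compete. One risk remains: attack of bromine at C3 followed by a shift of the SMe group to C2 would give the 3-bromo-2-(methylsulfanyl) isomer.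

**Further compounds**
F1 | step 1 | 2-(methylsulfanyl)-N-(3,4,5-tribromophenyl)acetamide | CSCC(=O)Nc1cc(Br)c(Br)c(Br)c1
F2 | step 1 | rac-2-chloro-2-(methylsulfanyl)-N-(3,4,5-tribromophenyl)acetamide | CSC(Cl)C(=O)Nc1cc(Br)c(Br)c(Br)c1
F3 | step 1 | acyl thionium pentachlorostannate, methyl{2-oxo-2-[(3,4,5-tribromophenyl)amino]ethylidene}sulfonium pentachlorostannate | C[S+]=CC(=O)Nc1cc(Br)c(Br)c(Br)c1.Cl[Sn-](Cl)(Cl)(Cl)Cl
F4 | step 2 | (2,2-dimethoxyethyl)(methyl)[(3,4,5-tribromophenyl)amino]sulfonium chloride, racemic at sulfur | COC(OC)C[S+](C)Nc1cc(Br)c(Br)c(Br)c1.[Cl-]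
F5 | step 2 | acetal azasulfonium ylide, 2,2-dimethoxy-1-{methyl[(3,4,5-tribromophenyl)amino]sulfonio}ethan-1-ide | COC(OC)[CH-][S+](C)Nc1cc(Br)c(Br)c(Br)c1
F6 | step 2 | rac-3,4,5-tribromo-2-[2,2-dimethoxy-1-(methylsulfanyl)ethyl]aniline | COC(OC)C(SC)c1c(N)cc(Br)c(Br)c1Br
F7 | step 2 | 4,5,6-tribromo-3-(methylsulfanyl)-1H-indole | CSc1c[nH]c2cc(Br)c(Br)c(Br)c12
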